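The 2,3-dihydrobenzofuran is read as a ring-contracted flavanone. If the exocyclic CH2O carbon on C3 is returned to the ring as a C4 carbonyl, O1–C2–C3 becomes the vinylogous ester of a chromone, in which C2 (bound to O1, β to C=O) is the electrophilic carbon. Everything rests on the bond between C2 and C1′ of the guaiacyl ring. A rhodium/chiral-diene 1,4-addition joins arylboronic acid 6 to the flat, achiral 6-iodo-8-methoxychromone 4 and sets C2 as (R) in one catalytic operation. An iodine(III)-induced 1,2-shift of the benzo ring then contracts the pyranone and relays C2 to C3 (trans). Reduction, chemoselective Mitsunobu acylation and a Heck reaction finish.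

Key step: step 4

Assumption: on chromone 4 the ligand (R,R)-Ph-bod* [(1R,4R)-2,5-diphenylbicyclo[2.2.2]octa-2,5-diene] is taken to induce the same facial sense as on 2-cyclohexenone, which corresponds to (R) at C2; its antipode is equally available and would be used if the sense were opposite.

Step 1
Reactants: 1 1-(2-hydroxy-3-methoxyphenyl)ethan-1-one
Product: 2 1-(2-hydroxy-5-iodo-3-methoxyphenyl)ethan-1-one
Conditions: NIS (1.05 equiv), TFA (10 mol %), MeCN, rt
Reagents that add atoms: N-iodosuccinimide, O=C1CCC(=O)N1I
Why: Electrophilic aromatic iodination, in which both ortho positions of the phenol are blocked, so the OH group directs iodine to the free para position C5, which is also meta to the deactivating acetyl group.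

Step 2
Reactants: 2 1-(2-hydroxy-5-iodo-3-methoxyphenyl)ethan-1-one
Product: 4 6-iodo-8-methoxy-4H-chromen-4-one, via enaminone 3 (not isolated)
Conditions: DMF-DMA (1.5 equiv), toluene, 100 °C; evaporate; conc. HCl, CH2Cl2, 40 °C
Reagents that add atoms: N,N-dimethylformamide dimethyl acetal, CN(C)C(OC)OC
Why: Enaminone route to chromones, in which the methyl ketone condenses with DMF-DMA and acid then induces addition of the phenol OH to the β-carbon with elimination of dimethylamine, closing the pyranone.

Step 3
Reactants: 5 (4-hydroxy-3-methoxyphenyl)boronic acid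
Product: 6 [3-methoxy-4-(pivaloyloxy)phenyl]boronic acid
Conditions: PivCl (1.1 equiv), Et3N (1.2 equiv), THF, 0 °C to rt; 1 M HCl work-up
Reagents that add atoms: pivaloyl chloride, CC(C)(C)C(=O)Cl
Why: Simple O-acylation of the phenol, any mixed boron–pivalate anhydride being hydrolysed back to B(OH)2 in the aqueous work-up.

Step 4
Reactants: 4 6-iodo-8-methoxy-4H-chromen-4-one; 6 [3-methoxy-4-(pivaloyloxy)phenyl]boronic acid (2 equiv)
Product: 7 4-[(2R)-6-iodo-8-methoxy-4-oxo-3,4-dihydro-2H-chromen-2-yl]-2-methoxyphenyl pivalate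
Conditions: [RhCl(C2H4)2]2 (2.5 mol %), (R,R)-Ph-bod* (5.5 mol %), KOH (0.2 equiv), toluene–H2O 10:1, 40 °C
Reagents that add atoms: none
Why: Hayashi–Miyaura asymmetric 1,4-addition, a reaction type established for chromones as a route to flavanones: boron-to-rhodium transmetalation of 6 gives an aryl–Rh(I)(diene) species, chromone 4 binds through C2=C3, syn carborhodation delivers the aryl group to C2 (bound to O1 and β to C4=O), and water protonates the oxa-π-allyl rhodium enolate to release 7 and Rh–OH. No ring is closed; the pyranone of 4 is kept as a temporary six-membered ring that step 5 contracts. The only new stereocenter, C2, is set by the C2-symmetric diene, whose phenyl groups allow only the binding mode in which the carbonyl side of the chromone points away from them, the facial sense that gives (R)-3-arylcyclohexanones and here corresponds to (R). Regioselectivity for C2 over 1,2-attack at C4=O follows from the polarisation of the vinylogous ester and the preference of aryl–Rh(I) for alkene insertion, and over-addition to the ketone of 7 is held back by the low temperature and the biphasic medium. Chemoselectivity is needed against the C6–I bond and the pivalate: Rh(I) should not insert into an aryl iodide at 40 °C, and the substoichiometric KOH is buffered by excess boronic acid, which also keeps 7 from racemising by retro-oxa-Michael ring opening. The O-pivaloyl group lowers the donor strength of the transferred aryl ring, which slows protodeboronation of 6 and ionisation of the new benzylic C2–O1 bond.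

Step 5
Reactants: 7 4-[(2R)-6-iodo-8-methoxy-4-oxo-3,4-dihydro-2H-chromen-2-yl]-2-methoxyphenyl pivalate
Product: 9 methyl (2R,3R)-5-iodo-7-methoxy-2-[3-methoxy-4-(pivaloyloxy)phenyl]-2,3-dihydro-1-benzofuran-3-carboxylate, via enol ether 8 (not isolated)
Conditions: PhI(OAc)2 (1.2 equiv), conc. H2SO4 (0.5 equiv), HC(OMe)3, rt
Reagents that add atoms: trimethyl orthoformate, COC(OC)OC
Why: Known hypervalent-iodine oxidative ring contraction of flavanones (1,2-aryl shift), in which enol ether 8 is attacked by iodine(III) at C3 anti to the C2 aryl group, methanol adds at C4, and the C4–C4a bond antiperiplanar to the equatorial C3–I bond migrates to C3 with inversion and loss of PhI, placing the new ester carbon trans to the aryl group and so setting C3 as (R) from C2 without touching C2.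

Step 6
Reactants: 9 methyl (2R,3R)-5-iodo-7-methoxy-2-[3-methoxy-4-(pivaloyloxy)phenyl]-2,3-dihydro-1-benzofuran-3-carboxylate
Product: 10 4-[(2R,3S)-3-(hydroxymethyl)-5-iodo-7-methoxy-2,3-dihydro-1-benzofuran-2-yl]-2-methoxyphenol
Conditions: DIBAL-H (6 equiv), CH2Cl2, −78 to 0 °C; aq. Rochelle salt
Reagents that add atoms: none
Why: Hydride reduction of both esters in one operation (methyl ester to CH2OH, aryl pivalate to the free phenol) under non-basic conditions that spare the aryl iodide and do not enolise C3, the change of the C3 descriptor to (S) being only a change of CIP priorities.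

Step 7
Reactants: 10 4-[(2R,3S)-3-(hydroxymethyl)-5-iodo-7-methoxy-2,3-dihydro-1-benzofuran-2-yl]-2-methoxyphenol
Product: 11 [(2R,3S)-2-(4-hydroxy-3-methoxyphenyl)-5-iodo-7-methoxy-2,3-dihydro-1-benzofuran-3-yl]methyl 3-methylbutanoate
Conditions: isovaleric acid (1.3 equiv), PPh3 (1.3 equiv), DIAD (1.3 equiv), THF, 0 °C to rt
Reagents that add atoms: 3-methylbutanoic acid (isovaleric acid), CC(C)CC(=O)O
Why: Mitsunobu esterification, chemoselective because only the aliphatic primary OH can be activated as an alkoxyphosphonium ion and the far more acidic carboxylic acid rather than the guaiacol OH supplies the nucleophile, with displacement at CH2 leaving both stereocenters untouched.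

Step 8
Reactants: 11 [(2R,3S)-2-(4-hydroxy-3-methoxyphenyl)-5-iodo-7-methoxy-2,3-dihydro-1-benzofuran-3-yl]methyl 3-methylbutanoate
Product: 12 [(2R,3S)-2-(4-hydroxy-3-methoxyphenyl)-7-methoxy-5-[(E)-3-oxoprop-1-en-1-yl]-2,3-dihydro-1-benzofuran-3-yl]methyl 3-methylbutanoate
Conditions: acrolein (3 equiv), Pd(OAc)2 (5 mol %), n-Bu4NCl (1 equiv), NaHCO3 (2.5 equiv), DMF, 40 °C
Reagents that add atoms: acrolein, C=CC=O
Why: Mizoroki–Heck reaction under Jeffery phase-transfer conditions, in which the aryl iodide reacts at low temperature with a base too weak to ionise the phenol or cleave the ester, and syn insertion followed by syn β-hydride elimination gives the (E)-enal.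

Compound list
1 | 1-(2-hydroxy-3-methoxyphenyl)ethan-1-one | CC(=O)c1cccc(OC)c1O | starting material
2 | 1-(2-hydroxy-5-iodo-3-methoxyphenyl)ethan-1-one | CC(=O)c1cc(I)cc(OC)c1O | intermediate
3 | (E)-3-(dimethylamino)-1-(2-hydroxy-5-iodo-3-methoxyphenyl)prop-2-en-1-one (enaminone, not isolated) | CN(C)/C=C/C(=O)c1cc(I)cc(OC)c1O | intermediate
4 | 6-iodo-8-methoxy-4H-chromen-4-one | O=c1ccoc2c(OC)cc(I)cc12 | intermediate
5 | (4-hydroxy-3-methoxyphenyl)boronic acid | COc1cc(B(O)O)ccc1O | starting material
6 | [3-methoxy-4-(pivaloyloxy)phenyl]boronic acid | COc1cc(B(O)O)ccc1OC(=O)C(C)(C)C | intermediate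
7 | 4-[(2R)-6-iodo-8-methoxy-4-oxo-3,4-dihydro-2H-chromen-2-yl]-2-methoxyphenyl pivalate, the (R)-flavanone | O=C1C[C@H](c2ccc(OC(=O)C(C)(C)C)c(OC)c2)Oc2c(OC)cc(I)cc21 | intermediate
8 | 4-[(2R)-6-iodo-4,8-dimethoxy-2H-chromen-2-yl]-2-methoxyphenyl pivalate (methyl enol ether, not isolated) | COC1=C[C@H](c2ccc(OC(=O)C(C)(C)C)c(OC)c2)Oc2c(OC)cc(I)cc21 | intermediate
9 | methyl (2R,3R)-5-iodo-7-methoxy-2-[3-methoxy-4-(pivaloyloxy)phenyl]-2,3-dihydro-1-benzofuran-3-carboxylate (trans) | COc1cc([C@@H]2Oc3c(OC)cc(I)cc3[C@H]2C(=O)OC)ccc1OC(=O)C(C)(C)C | intermediate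
10 | 4-[(2R,3S)-3-(hydroxymethyl)-5-iodo-7-methoxy-2,3-dihydro-1-benzofuran-2-yl]-2-methoxyphenol (trans) | COc1cc([C@@H]2Oc3c(OC)cc(I)cc3[C@H]2CO)ccc1O | intermediate
11 | [(2R,3S)-2-(4-hydroxy-3-methoxyphenyl)-5-iodo-7-methoxy-2,3-dihydro-1-benzofuran-3-yl]methyl 3-methylbutanoate | COc1cc([C@@H]2Oc3c(OC)cc(I)cc3[C@H]2COC(=O)CC(C)C)ccc1O | intermediate
12 | [(2R,3S)-2-(4-hydroxy-3-methoxyphenyl)-7-methoxy-5-[(E)-3-oxoprop-1-en-1-yl]-2,3-dihydro-1-benzofuran-3-yl]methyl 3-methylbutanoate (CNP0272976.1) | COc1cc([C@@H]2Oc3c(OC)cc(/C=C/C=O)cc3[C@H]2COC(=O)CC(C)C)ccc1O | target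

Total step count: 8. Longest linear sequence: 7 (steps 1, 2, 4, 5, 6, 7, 8).

Steps most likely to fail

Step 5 (ring contraction).
- What may go wrong: the C2 aryl group migrates instead of the benzo ring; the pyranone is dehydrogenated; C3 is simply α-methoxylated; iodine(III) attacks the arenes; or ee erodes by reversible acid-induced opening of the pyranone.
- Fallback: a Wolff ring contraction. It moves the same C4–C4a bond through a carbene, without acid or oxidant.
- It sets out from 7. Trifluoroacetylation of the lithium enolate (LiHMDS, CF3CO2CH2CF3, THF, −78 °C) should give the 3-trifluoroacetylflavanone F1.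
- Detrifluoroacetylative diazo transfer (MsN3, Et3N, H2O, MeCN, rt) should give the 3-diazoflavanone F2.
- Irradiation at 365 nm in MeOH should give the ring-contracted ketene F3. Methanol traps it with protonation of C3 anti to the aryl group, which should give mainly the cis ester F4.
- DBU in toluene then equilibrates C3 to the more stable trans ester, and the fallback comes back to the route at 9.

Step 4 (key 1,4-addition).
- What may go wrong: slow insertion into the electron-rich vinylogous ester; a second addition to the product ketone; insufficient facial selectivity; or loss of ee by reversible ring opening of the product.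
- Fallback: the same bond is formed without asymmetric induction, and the stereocenter is then secured by resolution.
- It sets out from 4 and 6. The more active achiral catalyst [Rh(OH)(cod)]2 (dioxane–H2O, 50 °C) should give the racemic flavanone F5.
- A kinetic resolution by Noyori asymmetric transfer hydrogenation follows (RuCl(p-cymene)[(S,S)-TsDPEN], HCO2H–Et3N, CH2Cl2, rt, stopped near half conversion).
- It should reduce the (2S)-enantiomer, for which catalyst control and attack anti to the aryl group coincide, to the cis-(2S,4S)-flavan-4-ol F6.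
- The unreacted (R)-ketone is separated by chromatography, and the fallback comes back to the route at 7.

Step 8 (Heck reaction with acrolein).
- What may go wrong: acrolein polymerises; the enal is arylated a second time; or the dihydrofuran ring opens through a p-quinone methide once the free phenol is deprotonated.
- Fallback: a base-free Stille coupling with a preformed, masked (E)-enal unit.
- It sets out from 11. The reagent is (E)-tributyl(3,3-diethoxyprop-1-en-1-yl)stannane, CCCC[Sn](CCCC)(CCCC)/C=C/C(OCC)OCC, with Pd2(dba)3 and AsPh3 in NMP at 40 °C.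
- This should give the enal diethyl acetal F7. PPTS in wet acetone at rt then hydrolyses it, and the fallback comes back to the route at 12.

Further compounds
F1 | step 5 | 4-[(2R)-6-iodo-8-methoxy-4-oxo-3-(trifluoroacetyl)-3,4-dihydro-2H-chromen-2-yl]-2-methoxyphenyl pivalate (C3 not defined, enolisable) | O=C(C1C(=O)c2cc(I)cc(OC)c2O[C@H]1c1ccc(OC(=O)C(C)(C)C)c(OC)c1)C(F)(F)F
F2 | step 5 | 4-[(2S)-3-diazo-6-iodo-8-methoxy-4-oxo-3,4-dihydro-2H-chromen-2-yl]-2-methoxyphenyl pivalate (same spatial arrangement at C2 as in 7, descriptor changed by CIP priority) | [N-]=[N+]=C1C(=O)c2cc(I)cc(OC)c2O[C@H]1c1ccc(OC(=O)C(C)(C)C)c(OC)c1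
F3 | step 5 | 4-[(2S)-5-iodo-7-methoxy-3-(oxomethylidene)-2,3-dihydro-1-benzofuran-2-yl]-2-methoxyphenyl pivalate (ketene, transient, C2 arrangement unchanged) | O=C=C1c2cc(I)cc(OC)c2O[C@H]1c1ccc(OC(=O)C(C)(C)C)c(OC)c1
F4 | step 5 | methyl (2R,3S)-5-iodo-7-methoxy-2-[3-methoxy-4-(pivaloyloxy)phenyl]-2,3-dihydro-1-benzofuran-3-carboxylate (cis) | COc1cc([C@@H]2Oc3c(OC)cc(I)cc3[C@@H]2C(=O)OC)ccc1OC(=O)C(C)(C)C
F5 | step 4 | racemic 4-(6-iodo-8-methoxy-4-oxo-3,4-dihydro-2H-chromen-2-yl)-2-methoxyphenyl pivalate | O=C1CC(c2ccc(OC(=O)C(C)(C)C)c(OC)c2)Oc2c(OC)cc(I)cc21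
F6 | step 4 | 4-[(2S,4S)-4-hydroxy-6-iodo-8-methoxy-3,4-dihydro-2H-chromen-2-yl]-2-methoxyphenyl pivalate (2,4-cis) | O[C@H]1C[C@@H](c2ccc(OC(=O)C(C)(C)C)c(OC)c2)Oc2c(OC)cc(I)cc21
F7 | step 8 | [(2R,3S)-5-[(E)-3,3-diethoxyprop-1-en-1-yl]-2-(4-hydroxy-3-methoxyphenyl)-7-methoxy-2,3-dihydro-1-benzofuran-3-yl]methyl 3-methylbutanoate | COc1cc([C@@H]2Oc3c(OC)cc(/C=C/C(OCC)OCC)cc3[C@H]2COC(=O)CC(C)C)ccc1O
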